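Ring A is disconnected by a Diels–Alder reaction that forms C3–C4 and C10–C5 (icetexane numbering, defined below). It exploits that C4 and C5 are the α- and β-carbons of the C19 γ-lactone and that oxygenated C1 lies para to C4 in ring A. The precursors are a (6R)-3-methylbutenolide carrying the ring C arene through C7, and a 2-silyloxydiene (C10, C1, C2, C3) bearing C20 as an acetal. In one operation the cycloaddition closes ring A, sets quaternary C4 and C5 from the temporary C6 centre, and installs the C1 carbonyl and the C20 electrophile. Acid then closes ring B at C9 and turns C6/C7 into the enol lactone alkene; C1 reduction and arene oxidation finish.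

Key step: step 10

Remarks on the chemistry
- Numbering: ring A = C1–C5 and C10; ring B = C5, C6, C7, C8, C9, C20, C10; ring C = C8, C9, C11–C14; C18 = methyl on C4; C19 = lactone carbonyl, bound through O to C6. The target is (1R,4S,5R).
- Ar = 2,4,5-trimethoxy-3-(propan-2-yl)phenyl; its ring carbon 1 is C8 and its only C–H (ring carbon 6) is C9.
- Assumption: the configurations at C7, C10 and C20 of the intermediates need not be uniform, because these centres become sp2 in step 11; any C7 or C10 epimer is carried along.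

Step 1
Reactants: 1 1,2,4-trimethoxybenzene; 2 acetone
Product: 4 2-(2,3,6-trimethoxyphenyl)propan-2-ol, via (2,3,6-trimethoxyphenyl)lithium 3 (not isolated)
Conditions: n-BuLi, THF, 0 °C; then acetone, −78 → 23 °C; H2O
Reagents that add atoms: none
Why: Directed ortho-lithiation takes the C–H flanked by two methoxy groups, the most acidic and best coordinated site, and the aryllithium adds 1,2 to acetone.

Step 2
Reactants: 4 2-(2,3,6-trimethoxyphenyl)propan-2-ol
Product: 5 1,2,4-trimethoxy-3-(propan-2-yl)benzene
Conditions: Et3SiH, CF3CO2H, CH2Cl2, 0 → 23 °C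
Reagents that add atoms: none
Why: Ionic hydrogenation, in which the acid ionises the tertiary benzylic alcohol (cation stabilised by two ortho methoxy groups) and the silane delivers hydride.

Step 3
Reactants: 5 1,2,4-trimethoxy-3-(propan-2-yl)benzene; 6 dichloromethyl methyl ether
Product: 7 2,4,5-trimethoxy-3-(propan-2-yl)benzaldehyde (CHO carbon = C7)
Conditions: TiCl4, CH2Cl2, −78 → 0 °C; then H2O
Reagents that add atoms: water, O
Why: Rieche formylation (electrophilic aromatic substitution) should go to the free position that is ortho to one methoxy group and para to another, the more activated of the two C–H sites.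

Step 4
Reactants: 8 3-methylfuran-2(5H)-one
Product: 9 tert-butyl(dimethyl)[(3-methylfuran-2-yl)oxy]silane
Conditions: TBSOTf, Et3N, CH2Cl2, 0 °C
Reagents that add atoms: tert-butyldimethylsilyl trifluoromethanesulfonate, CC(C)(C)[Si](C)(C)OS(=O)(=O)C(F)(F)F
Why: Soft enolisation and O-silylation of the butenolide gives the aromatic 2-silyloxyfuran, the standard dienoxysilane for vinylogous aldol chemistry.

Step 5
Reactants: 7 2,4,5-trimethoxy-3-(propan-2-yl)benzaldehyde; 9 tert-butyl(dimethyl)[(3-methylfuran-2-yl)oxy]silane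
Product: 10 (5R)-5-[(S)-hydroxy(Ar)methyl]-3-methylfuran-2(5H)-one (anti adduct; 6R,7S in icetexane numbering)
Conditions: SiCl4 (1.1 equiv), (R,R)-N,N′-bis[3,5-dimethyl-4-oxido-3,5-dihydro-4H-dinaphtho[2,1-d:1′,2′-f][1,3,2]diazaphosphepin-4-yl]-N,N′-dimethylpentane-1,5-diamine (5 mol %; the antipode is taken that directs attack to the aldehyde Re face), iPr2NEt (10 mol %), CH2Cl2, −78 °C; aq. NaHCO3
Reagents that add atoms: none
Why: Catalytic enantioselective vinylogous Mukaiyama aldol reaction (Lewis-base-activated SiCl4), in which the dienoxysilane reacts at its γ-carbon through an open anti transition state and the chiral silicon cation complex selects the aldehyde Re face, so that C6 (R) and the temporary C7 (S) are set by the catalyst.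

Step 6
Reactants: 10 (5R)-5-[(S)-hydroxy(Ar)methyl]-3-methylfuran-2(5H)-one
Product: 11 (5R)-5-[(S)-{[tert-butyl(dimethyl)silyl]oxy}(Ar)methyl]-3-methylfuran-2(5H)-one
Conditions: TBSOTf, 2,6-lutidine, CH2Cl2, −78 °C
Reagents that add atoms: tert-butyldimethylsilyl trifluoromethanesulfonate, CC(C)(C)[Si](C)(C)OS(=O)(=O)C(F)(F)F
Why: Silylation with a silyl triflate and a hindered pyridine base at low temperature protects the alcohol without γ-deprotonation of the butenolide (which would eliminate the C7 oxygen), and the bulky group later shields one face.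

Step 7
Reactants: 12 methyl 3,3-dimethoxypropanoate
Product: 13 N,3,3-trimethoxy-N-methylpropanamide
Conditions: MeNH(OMe)·HCl, iPrMgCl, THF, −20 → 0 °C
Reagents that add atoms: N,O-dimethylhydroxylamine hydrochloride, CNOC.Cl
Why: Weinreb amide formation by addition of the magnesium amide to the ester; the acetal is inert to base.

Step 8
Reactants: 13 N,3,3-trimethoxy-N-methylpropanamide; 14 vinylmagnesium bromide
Product: 15 5,5-dimethoxypent-1-en-3-one
Conditions: THF, 0 °C; inverse quench into cold 0.5 M HCl; used at once (BHT)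
Reagents that add atoms: none
Why: Weinreb ketone synthesis, in which the chelated tetrahedral intermediate prevents over-addition and the acidic quench keeps the liberated amine from adding to the vinyl ketone.

Step 9
Reactants: 15 5,5-dimethoxypent-1-en-3-one
Product: 16 (3Z)-5,5-dimethoxy-3-[(trimethylsilyl)oxy]penta-1,3-diene (C3=C2–C1(OSi)=C10–C20)
Conditions: TMSOTf, Et3N, Et2O, −20 → 0 °C
Reagents that add atoms: trimethylsilyl trifluoromethanesulfonate, C[Si](C)(C)OS(=O)(=O)C(F)(F)F
Why: Amine-buffered soft enolisation can occur only at C10 and should give the thermodynamically preferred Z silyl enol ether, i.e. a 2-silyloxydiene whose C20 substituent lies outside the s-cis diene.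

Step 10
Reactants: 11 (5R)-5-[(S)-{[tert-butyl(dimethyl)silyl]oxy}(Ar)methyl]-3-methylfuran-2(5H)-one; 16 (3Z)-5,5-dimethoxy-3-[(trimethylsilyl)oxy]penta-1,3-diene
Product: 18 (3R,3aR,4R,7aS)-3-[(S)-{[tert-butyl(dimethyl)silyl]oxy}(Ar)methyl]-4-(dimethoxymethyl)-7a-methylhexahydro-2-benzofuran-1,5-dione (4S,5R,6R,7S,10R; cis-fused lactone/ring A, C1 ketone, C20 acetal on C10), via silyl enol ether cycloadduct 17 (not isolated)
Conditions: 16 (3 equiv), BHT, PhMe, 150 °C, sealed tube; then K2CO3 (cat.), MeOH, 0 °C
Reagents that add atoms: none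
Why: Thermal normal-electron-demand [4+2] cycloaddition between the HOMO of the 2-silyloxydiene (largest coefficient at C10) and the LUMO of the butenolide (largest at C5), concerted but asynchronous, so that the C10–C5 bond leads and the C3–C4 bond completes ring A. The closest known reaction type is the Diels–Alder reaction of 5-substituted 3-methylfuran-2(5H)-ones with 2-silyloxy-1,3-dienes, which builds an α-quaternary cis-fused lactone. Ring A is closed as a six-membered ring in the suprafacial [4+2] mode, both new σ-bonds lying in the ring. C4 and C5 are created together: suprafacial addition makes the lactone cis-fused (C18 methyl and H5 cis), and the diene adds to the butenolide face anti to the bulky C6 CH(OTBS)Ar group, so the 6R centre translates into 4S,5R; C10 follows from the endo mode but is erased in step 11. The step needs para regioselectivity (C1–O para to C4), secured by the silyloxy group, and s-cis reactivity, secured by the Z enol ether that keeps C20 outside; carbonate in methanol then cleaves only the trimethylsilyl enol ether.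

Step 11
Reactants: 18 keto acetal (4S,5R,6R,7S,10R)
Product: 21 (4S,5R)-11,12,14-trimethoxy-1-oxo-9(10→20)-abeo-abieta-6,8,10(20),11,13-pentaen-19,6-olide (tetracyclic dienone enol lactone), via 20-methoxy ring B ether 19 (not isolated), via C7-silyloxy dienone 20 (not isolated)
Conditions: p-TsOH (anhydrous, 0.3 equiv), 5 Å MS, PhMe (0.01 M), 23 → 70 °C
Reagents that add atoms: none
Why: Acid-triggered Bradsher-type cyclodehydration cascade, in which the β-keto acetal ionises to a C20 oxocarbenium ion, Friedel–Crafts attack by C9 (the only unsubstituted arene position, ortho to OMe) closes the seven-membered ring B, E1 loss of methanol gives the C10=C20 enone, and E1 loss of the benzylic C7 silyloxy group gives the C6=C7 enol lactone, erasing the temporary C6, C7 and C10 centres.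

Step 12
Reactants: 21 tetracyclic dienone enol lactone
Product: 22 (1R,4S,5R)-1-hydroxy-11,12,14-trimethoxy-9(10→20)-abeo-abieta-6,8,10(20),11,13-pentaen-19,6-olide
Conditions: (S)-2-methyl-CBS-oxazaborolidine [(S)-1-methyl-3,3-diphenyltetrahydro-1H,3H-pyrrolo[1,2-c][1,3,2]oxazaborole] (0.3 equiv), catecholborane (1.5 equiv), PhMe, −78 °C; MeOH, pH 7 buffer
Reagents that add atoms: none
Why: Corey–Bakshi–Shibata reduction, in which the fully substituted C10 alkenyl group acts as the large and C2H2 as the small substituent so that the (S)-catalyst should give 1R, reinforced by hydride approach to the convex face of the cis-fused lactone/ring A bicycle; catecholborane at −78 °C should leave the enol lactone and the alkenes untouched.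

Step 13
Reactants: 22 allylic alcohol (1R,4S,5R)
Product: 23 (1R,4S,5R)-1-hydroxy-12-methoxy-11,14-dioxo-9(10→20)-abeo-abieta-6,8,10(20),12-tetraen-19,6-olide
Conditions: (NH4)2Ce(NO3)6 (2.5 equiv), MeCN/H2O 4:1, 0 °C, short reaction time
Reagents that add atoms: water, O
Why: Oxidative demethylation of the para-dimethoxy pair (C11, C14) through the arene radical cation and water addition should give the 12-methoxy-para-quinone faster than the alcohol or the enol lactone can react.

Step 14
Reactants: 23 12-O-methyl derivative of the target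
Product: 24 (1R,4S,5R)-1,12-dihydroxy-11,14-dioxo-9(10→20)-abeo-abieta-6,8,10(20),12-tetraen-19,6-olide
Conditions: LiI (5 equiv), EtOAc, 70 °C, dark; cold 0.1 M HCl work-up
Reagents that add atoms: none
Why: SN2 demethylation by iodide at the methyl of the vinylogous ester (the 2-hydroxyquinone anion leaves like a carboxylate), a neutral method that should spare the enol lactone, the allylic alcohol and the acidic C5–H.

Compound list
1 | 1,2,4-trimethoxybenzene | COc1ccc(OC)c(OC)c1 | starting material
2 | acetone | CC(C)=O | starting material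
3 | (2,3,6-trimethoxyphenyl)lithium | [Li]c1c(OC)ccc(OC)c1OC | intermediate
4 | 2-(2,3,6-trimethoxyphenyl)propan-2-ol | COc1ccc(OC)c(C(C)(C)O)c1OC | intermediate
5 | 1,2,4-trimethoxy-3-(propan-2-yl)benzene | COc1ccc(OC)c(C(C)C)c1OC | intermediate
6 | dichloromethyl methyl ether | COC(Cl)Cl | starting material
7 | 2,4,5-trimethoxy-3-(propan-2-yl)benzaldehyde | COc1cc(C=O)c(OC)c(C(C)C)c1OC | intermediate
8 | 3-methylfuran-2(5H)-one | CC1=CCOC1=O | starting material
9 | tert-butyl(dimethyl)[(3-methylfuran-2-yl)oxy]silane | Cc1ccoc1O[Si](C)(C)C(C)(C)C | intermediate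
10 | (5R)-5-[(S)-hydroxy(Ar)methyl]-3-methylfuran-2(5H)-one | CC1=C[C@@H](OC1=O)[C@@H](O)c1cc(OC)c(OC)c(C(C)C)c1OC | intermediate
11 | (5R)-5-[(S)-{[tert-butyl(dimethyl)silyl]oxy}(Ar)methyl]-3-methylfuran-2(5H)-one | CC1=C[C@@H](OC1=O)[C@@H](O[Si](C)(C)C(C)(C)C)c1cc(OC)c(OC)c(C(C)C)c1OC | intermediate
12 | methyl 3,3-dimethoxypropanoate | COC(=O)CC(OC)OC | starting material
13 | N,3,3-trimethoxy-N-methylpropanamide | CON(C)C(=O)CC(OC)OC | intermediate
14 | vinylmagnesium bromide | C=C[Mg]Br | starting material
15 | 5,5-dimethoxypent-1-en-3-one | C=CC(=O)CC(OC)OC | intermediate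
16 | (3Z)-5,5-dimethoxy-3-[(trimethylsilyl)oxy]penta-1,3-diene | C=C/C(=C/C(OC)OC)O[Si](C)(C)C | intermediate
17 | Diels–Alder adduct as C1 trimethylsilyl enol ether (4S,5R,6R,7S,10S; C1=C2) | O=C1O[C@@H]([C@@H](O[Si](C)(C)C(C)(C)C)c3cc(OC)c(OC)c(C(C)C)c3OC)[C@@H]2[C@H](C(OC)OC)C(O[Si](C)(C)C)=CC[C@]12C | intermediate
18 | (3R,3aR,4R,7aS)-3-[(S)-{[tert-butyl(dimethyl)silyl]oxy}(Ar)methyl]-4-(dimethoxymethyl)-7a-methylhexahydro-2-benzofuran-1,5-dione | O=C1O[C@@H]([C@@H](O[Si](C)(C)C(C)(C)C)c3cc(OC)c(OC)c(C(C)C)c3OC)[C@@H]2[C@H](C(OC)OC)C(=O)CC[C@]12C | intermediate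
19 | ring B closed 20-methoxy ether: (4S,5R,6R,7S)-7-silyloxy-11,12,14,20-tetramethoxy-1-oxo-9(10→20)-abeo-abieta-8,11,13-trien-19,6-olide (C10/C20 epimers) | O=C1O[C@H]2[C@@H](O[Si](C)(C)C(C)(C)C)c3c(OC)c(C(C)C)c(OC)c(OC)c3C(OC)C3C(=O)CC[C@@]1(C)[C@@H]32 | intermediate
20 | (4S,5R,6R,7S)-7-{[tert-butyl(dimethyl)silyl]oxy}-11,12,14-trimethoxy-1-oxo-9(10→20)-abeo-abieta-8,10(20),11,13-tetraen-19,6-olide | O=C1O[C@H]2[C@@H](O[Si](C)(C)C(C)(C)C)c3c(OC)c(C(C)C)c(OC)c(OC)c3C=C3C(=O)CC[C@@]1(C)[C@@H]32 | intermediate
21 | (4S,5R)-11,12,14-trimethoxy-1-oxo-9(10→20)-abeo-abieta-6,8,10(20),11,13-pentaen-19,6-olide | COc1c(C(C)C)c(OC)c(OC)c2c1C=C1OC(=O)[C@@]3(C)CCC(=O)C(=C2)[C@@H]13 | intermediate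
22 | (1R,4S,5R)-1-hydroxy-11,12,14-trimethoxy-9(10→20)-abeo-abieta-6,8,10(20),11,13-pentaen-19,6-olide | COc1c(C(C)C)c(OC)c(OC)c2c1C=C1OC(=O)[C@@]3(C)CC[C@@H](O)C(=C2)[C@@H]13 | intermediate
23 | 12-O-methyl derivative of the target | CC(C)C1=C(OC)C(=O)C2=C(C=C3OC(=O)[C@@]4(C)CC[C@@H](O)C(=C2)[C@@H]34)C1=O | intermediate
24 | (1R,4S,5R)-1,12-dihydroxy-11,14-dioxo-9(10→20)-abeo-abieta-6,8,10(20),12-tetraen-19,6-olide | CC(C)C1=C(O)C(=O)C2=C(C=C3OC(=O)[C@@]4(C)CC[C@@H](O)C(=C2)[C@@H]34)C1=O | target

Total step count: 14. Longest linear sequence: 10 steps (steps 1, 2, 3, 5, 6, 10, 11, 12, 13, 14); steps 4 and 7–9 make the two side fragments.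

Steps most likely to fail

Step 10. The trisubstituted, α-methylated butenolide may react too slowly with the terminally substituted diene, so that the diene decomposes before cycloaddition or facial selectivity erodes at the temperature needed. Fallback: ring A is closed with the more reactive unsubstituted diene and C20 is added afterwards. Compound 11 is heated with trans-1-methoxy-3-(trimethylsilyloxy)buta-1,3-diene (PhMe, 130 °C), with the same anti facial control, to give the methoxy silyl enol ether cycloadduct F1. Dilute HCl in THF then removes methanol and the silyl group to give the ring A enone F2 (C1 ketone, C2=C3). Kinetic enolisation at C10, the only enolisable position (LiHMDS, TMSCl, THF, −78 °C), gives the cross-conjugated silyl dienol ether F3. Mukaiyama-type alkoxyalkylation with HC(OMe)3 and BF3·OEt2 (CH2Cl2, −78 °C) gives the C10-dimethoxymethyl enone F4. Hydrogenation of C2=C3 (H2, Pd/C, EtOAc) returns to the route at 18, as a C10 epimer mixture that converges in step 11.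

Step 11. The benzylic C7 silyl ether may ionise before ring B closes, or the arene may be too weak a nucleophile, so that oligomerisation or double-bond migration competes with the Friedel–Crafts closure. Fallback: the C9–C20 bond is made by palladium catalysis instead. Compound 18 is brominated at C9, its only free aromatic position (NBS, MeCN, 0 °C), to give the C9-bromo keto acetal F5. Warming with PPTS in benzene eliminates methanol to give the C9-bromo 2-(methoxymethylene) ketone F6. Intramolecular Heck arylation at C20 followed by β-methoxide elimination (Pd(OAc)2, P(o-tol)3, Ag2CO3, DMF, 90 °C) returns to the route at 20. Compound 20 is then isolated and taken to 21 with p-TsOH in PhMe at 60 °C.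

Step 14. Demethylation may be incomplete, or iodide may reduce the quinone, or the allylic alcohol may decompose on prolonged heating. Fallback: the end game is reordered so that the methyl ether is cleaved before the sensitive alcohol exists. Compound 21 is oxidised with (NH4)2Ce(NO3)6 (MeCN/H2O, 0 °C) to the 12-methoxyquinone C1 ketone F7. Chelation-assisted cleavage of the methoxy group next to the C11 carbonyl (BCl3, CH2Cl2, −78 °C) gives the 12-hydroxyquinone C1 ketone F8. Luche reduction (NaBH4, CeCl3, MeOH, −78 °C) reduces the C1 ketone from the convex face and, transiently, the quinone, giving the hydroquinone F9. Air oxidation on work-up restores the quinone and returns to the route at 24.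

Further compounds
F1 | step 10 | methoxy silyl enol ether cycloadduct (C3 epimers) | O=C1O[C@@H]([C@@H](O[Si](C)(C)C(C)(C)C)c3cc(OC)c(OC)c(C(C)C)c3OC)[C@@H]2CC(O[Si](C)(C)C)=CC(OC)[C@]12C
F2 | step 10 | ring A enone (C1 ketone, C2=C3) | O=C1O[C@@H]([C@@H](O[Si](C)(C)C(C)(C)C)c3cc(OC)c(OC)c(C(C)C)c3OC)[C@@H]2CC(=O)C=C[C@]12C
F3 | step 10 | cross-conjugated silyl dienol ether (C1=C10, C2=C3) | O=C1O[C@@H]([C@@H](O[Si](C)(C)C(C)(C)C)c3cc(OC)c(OC)c(C(C)C)c3OC)[C@@H]2C=C(O[Si](C)(C)C)C=C[C@]12C
F4 | step 10 | C10-dimethoxymethyl enone (C10 epimers) | O=C1O[C@@H]([C@@H](O[Si](C)(C)C(C)(C)C)c3cc(OC)c(OC)c(C(C)C)c3OC)[C@@H]2C(C(OC)OC)C(=O)C=C[C@]12C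
F5 | step 11 | C9-bromo keto acetal | O=C1O[C@@H]([C@@H](O[Si](C)(C)C(C)(C)C)c3c(Br)c(OC)c(OC)c(C(C)C)c3OC)[C@@H]2[C@H](C(OC)OC)C(=O)CC[C@]12C
F6 | step 11 | C9-bromo 2-(methoxymethylene) ketone (E/Z) | O=C1O[C@@H]([C@@H](O[Si](C)(C)C(C)(C)C)c3c(Br)c(OC)c(OC)c(C(C)C)c3OC)[C@@H]2C(=COC)C(=O)CC[C@]12C
F7 | step 14 | 12-methoxyquinone C1 ketone | CC(C)C1=C(OC)C(=O)C2=C(C=C3OC(=O)[C@@]4(C)CCC(=O)C(=C2)[C@@H]34)C1=O
F8 | step 14 | 12-hydroxyquinone C1 ketone | CC(C)C1=C(O)C(=O)C2=C(C=C3OC(=O)[C@@]4(C)CCC(=O)C(=C2)[C@@H]34)C1=O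
F9 | step 14 | 1,11,12,14-tetrahydroxy hydroquinone (not isolated) | CC(C)c1c(O)c(O)c2c(C=C3OC(=O)[C@@]4(C)CC[C@@H](O)C(=C2)[C@@H]34)c1O
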